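**Structural features**

The target is a diester of a cyclobutane that carries carboxylates at C1/C3 and 4-hydroxyphenyl groups at C2/C4 in the α-truxillate (head-to-tail) pattern: each ester is cis to one aryl neighbour and trans to the other, so the core alone is centrosymmetric and achiral. Both carboxylates are esterified by the same amino alcohol, a cis-fused octahydrocyclopenta[c]pyridine: an N2-methylpiperidine (C1–N2–C3–C4–C4a–C7a) fused through C4a–C7a to a cyclopentane (C4a–C5–C6–C7–C7a), with methyl groups at C4 and C7 and the ester oxygen at C6, configuration (4R,4aS,6R,7S,7aR). In each unit five stereocentres are contiguous: H4, H4a and H7a are mutually cis on the convex face, and the C7 methyl and C6 oxygen also lie on the convex face, cis to each other and trans to the C7a–C1 bond. Fragile points are the two hindered secondary esters (their cyclobutane α-CH centres epimerise with base), the cyclobutane itself (cycloreversion under light), the free phenols and the two basic tertiary amines. The real difficulty is not the cyclobutane, whose four centres form together in a crystal lattice, but the ten stereocentres in the two copies of the bicyclic amine, above all the all-cis C4/C4a/C7a triad next to the C7/C6 pair, and the acylation of the crowded C6 oxygen cis to the C7 methyl. The key step exploits the piperidine ring: it is substituted at C7a, C4a and C4, unsubstituted at C1 and C3, and its three ring hydrogens are cis, which is the signature of hydrogen added to one face of a pyridine. The bicycle therefore maps onto a flat cyclopenta[c]pyridinium in which only C6 and C7 of the five-membered ring are stereogenic.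

**Logic of the disconnections**

18 ⇒ 17. The two aryl O–Si bonds are cut. The phenols must be masked because they would compete as nucleophiles in the esterification. The forward step needs a fluoride source that leaves the hindered esters and the cyclobutane α-centres alone.

17 ⇒ 16 + 2 × 12. The two C6–O bonds are cut on the alkyl side, so each ester oxygen comes from the acid and C6 is inverted on bond formation. This splits the molecule into one achiral diacid and two copies of one amine. It also turns the crowded convex-face ester into the product of an SN2 reaction on the concave-face alcohol, which is the epimer a small hydride should give. The forward step must invert twice without elimination and without base at the cyclobutane.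

16 ⇒ 14 ⇒ 13 (15 is a transient). Two cyclobutane bonds are cut, C1–C2 and C3–C4 in the numbering of the (1α,2α,3β,4β) name, that is, the bonds that join each carboxyl-bearing carbon to its cis aryl-bearing neighbour. This is the reverse of a head-to-tail [2+2] of two molecules of 13. All four ring centres and the regiochemistry come from crystal packing, so the core costs one step from a commodity acid. The demand is a centrosymmetric head-to-tail arrangement of the alkenes in the crystal.

12 ⇒ 11. The C6–H bond is cut back to the ketone. The gain is that C6 becomes trigonal and C7 becomes enolisable. The forward reduction must deliver hydride from the convex face.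

11 ⇒ 9 (through 10). The C7 configuration of 11 is recognised as the thermodynamic one (methyl on the convex face, trans to C7a–C1), so it can come from its epimer by enolisation after oxidation of a C6 carbinol. The consequence is that C6 and C7 of 9 are expendable: they can carry whatever configuration best controls the step before. The demand is a clear thermodynamic preference at C7, which the cis-fused skeleton provides.

9 ⇒ 8 (key disconnection). Five C–H bonds at C1, C3, C4, C4a and C7a are cut, which aromatises the piperidine to a pyridinium ring. Three contiguous stereocentres disappear and the precursor is flat, with only the cis C6–OH/C7–Me pair left as stereochemical information. In one sentence, the route is the one-face saturation of the enantioenriched cyclopenta[c]pyridinium salt 8. The forward step must add all hydrogens to the face opposite the C6/C7 substituents and keep the syn relationship at C4.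

8 ⇒ 7. The N–CH3 bond is cut. Quaternisation activates the ring for reduction and installs the N-methyl group in the same operation.

7 ⇒ 6. The C6–H bond is cut back to a ketone whose C7 centre is benzylic and α to the carbonyl, hence configurationally labile. One catalytic reduction with dynamic kinetic resolution then sets C6 and C7 together, and these are the only centres the route takes from a chiral reagent. The demand is fast racemisation at C7 and cis-selective, enantioselective hydride delivery.

6 ⇒ 4 (5 is a transient). The C7a–C7 bond is cut (aryl–alkene coupling), with a redox isomerisation of the resulting allylic alcohol to the ketone. The five-membered ring comes from an ortho-bromo picolyl carbinol. The demand is 5-exo ring closure and migration of the exocyclic double bond into the enol.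

4 ⇒ 1 + 2 (3 is a transient). The C5–C6 bond is cut between the picolyl carbon and an aldehyde. Both pieces are simple: a bromolutidine and acrolein. The demand is selective deprotonation of the C4 methyl beside an aryl bromide and 1,2-addition to the enal.

**Other disconnections considered**

Alternative 1: the first idea. The same two ester C–O bonds are cut to 16 and 12, but 12 is built cyclopentane-first. The forward key step would be conjugate addition of a methyl cuprate to the enone A1 trans to its silyloxy group, with Mannich trapping of the enolate to the trisubstituted cyclopentanone A2. The piperidine would then be closed at C4–C4a from the ketone (enol triflate, reductive Heck onto the methallyl group) and hydrogenated. This sets C7, C7a and C6 one event at a time. C4 and C4a are left to a late hydrogenation of a hindered alkene controlled by a single neighbouring centre. A2 is a β-silyloxy ketone prone to elimination, and the sequence to 12 would be roughly twice as long. The chosen plan sets C4/C4a/C7a in one operation on a flat precursor.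

Alternative 2: cut C7a–C4a, C5–C6 and C6–C7 in an intramolecular Pauson–Khand reaction of the nitrogen-tethered 1,7-enyne A3 (C4 bought as a Roche-ester-derived centre), giving the bicyclic enone A4. Convex-face hydrogenation, C7 epimerisation and exchange of N-sulfonyl for N-methyl would follow. The step closes both rings, but the C4 methyl must control C4a through a chair-like insertion transition state. The required isomer (H4 cis to H4a) needs that methyl pseudo-axial on the forming six-membered ring, and the pseudo-equatorial arrangement, which leads to the 4-epi series, is expected to be at least competitive. In addition, 1,7-enynes cyclise more slowly than 1,6-enynes, and the change of nitrogen substituent adds steps. In the chosen plan the C4/C4a relationship follows from syn addition and cannot be mis-set by a conformational preference.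

Alternative 3: cut the cyclobutane last, by [2+2] photodimerisation of the monomeric coumarate ester A5 (from 12 and a protected form of 13). The sequence would be convergent on paper and biomimetic. In solution, however, cinnamates relax by E/Z isomerisation and, when they do dimerise, give head-to-head products. Head-to-tail coupling needs a crystal of A5 with the right packing, which cannot be predicted for a flexible amino ester, and the most advanced intermediate would be staked on it. The plan also leaves the bicyclic amine, the real problem, unsolved. The chosen plan performs the lattice-controlled dimerisation on the simple acid 13.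

Key step: step 5

Assumptions:
- 3-Bromo-4,5-dimethylpyridine (1) is taken as a catalogue building block.
- The (S,S)-catalyst in step 3 is assumed to give the (6S,7R)-alcohol; if the sense of induction is opposite, the (R,R)-catalyst is used and nothing else changes.
- Crystalline 13 is taken to adopt the centrosymmetric head-to-tail packing usual for para-substituted trans-cinnamic acids.
- Locants follow cyclopenta[c]pyridine numbering (N2, ring fusion C4a/C7a).

**Route**

Step 1
Reactants: 1 3-bromo-4,5-dimethylpyridine; 2 acrolein (prop-2-enal)
Product: 4 rac-1-(3-bromo-5-methylpyridin-4-yl)but-3-en-2-ol, via picolyllithium 3 (not isolated)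
Conditions: LDA (1.1 equiv), THF, −78 °C; then 2, −78 °C; AcOH quench
Reagents that add atoms: none
Why: Lateral lithiation: the C4 methyl of the pyridine (γ-picoline type) is far more acidic than the C5 methyl and the amide base does not touch the C–Br bond; the picolyllithium should add 1,2 to the enal at low temperature; the carbinol centre is racemic and is erased in step 2.

Step 2
Reactants: 4 rac-1-(3-bromo-5-methylpyridin-4-yl)but-3-en-2-ol
Product: 6 rac-4,7-dimethyl-5,7-dihydro-6H-cyclopenta[c]pyridin-6-one, via methylidene alcohol 5 (not isolated)
Conditions: Pd(OAc)2 (5 mol %), P(o-tol)3 (12 mol %), Et3N (2 equiv), DMF, 90 °C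
Reagents that add atoms: none
Why: Intramolecular Mizoroki–Heck reaction: 5-exo-trig carbopalladation of the vinyl group forms C7a–C7, β-hydride elimination gives the exocyclic allylic alcohol 5, and Pd–H re-addition/elimination towards the carbinol C–H should move the double bond into the enol and so give the ketone, the thermodynamic sink; C7 of 6 is configurationally labile, so no stereocontrol is needed.

Step 3
Reactants: 6 rac-4,7-dimethyl-5,7-dihydro-6H-cyclopenta[c]pyridin-6-one
Product: 7 (6S,7R)-4,7-dimethyl-6,7-dihydro-5H-cyclopenta[c]pyridin-6-ol (cis)
Conditions: RuCl(p-cymene)[(S,S)-TsDPEN] (2 mol %), HCO2H/Et3N (5:2), DMF, 40 °C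
Reagents that add atoms: none
Why: Noyori–Ikariya asymmetric transfer hydrogenation with dynamic kinetic resolution: C7–H (α to C=O and benzylic to the pyridine) racemises through the enol in the amine-containing medium while the catalyst reduces one ketone enantiomer faster, hydride entering anti to the C7 methyl, so a single cis alcohol should form; C6 (S) and C7 (R) are both set by the catalyst.

Step 4
Reactants: 7 (6S,7R)-4,7-dimethyl-6,7-dihydro-5H-cyclopenta[c]pyridin-6-ol
Product: 8 (6S,7R)-6-hydroxy-2,4,7-trimethyl-6,7-dihydro-5H-cyclopenta[c]pyridin-2-ium 4-methylbenzenesulfonate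
Conditions: MeOTs (1.05 equiv), MeCN, 60 °C
Reagents that add atoms: methyl 4-methylbenzenesulfonate, COS(=O)(=O)c1ccc(C)cc1
Why: Menshutkin N-alkylation of the unhindered pyridine nitrogen (flanked by C1–H and C3–H); the neutral secondary alcohol is not alkylated by a sulfonate ester without base, and tosylate is a counter-ion that does not poison platinum.

Step 5
Reactants: 8 (6S,7R)-6-hydroxy-2,4,7-trimethyl-6,7-dihydro-5H-cyclopenta[c]pyridin-2-ium 4-methylbenzenesulfonate
Product: 9 (4R,4aS,6S,7R,7aR)-2,4,7-trimethyloctahydro-1H-cyclopenta[c]pyridin-6-ol
Conditions: H2 (4 atm), PtO2 (10 mol %), MeOH, rt; then aq. NaOH, extraction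
Reagents that add atoms: none
Why: Heterogeneous hydrogenation of an N-alkylpyridinium salt over platinum, the classical route to N-alkylpiperidines and closest to the cis-selective reduction of ring-fused and 3,4,5-substituted pyridinium salts: the cation adsorbs flat on the metal and hydrogen is passed stepwise from the surface to the adsorbed face of C1, C3, C4, C4a and C7a. No ring is closed; the aromatic ring becomes the piperidine and five C–H bonds form, three of them at new stereocentres. C4, C4a and C7a are set relative to one another by this suprafacial delivery, so H4, H4a and H7a end up cis and the ring fusion is cis (the trans-fused isomer is also the more strained one). The face is chosen by the substrate: in 8 the C7 methyl (benzylic, next to C7a) and the C6 hydroxyl are cis and both on the same face, so only the opposite face can lie on the surface and hydrogen enters anti to both, which gives 4R,4aS,7aR. The step needs this facial choice and needs the cis relationship at C4 to survive, which means that no half-reduced enamine may desorb and equilibrate through its iminium ion. Quaternisation makes the ring electron-poor so that saturation should be fast at room temperature in neutral methanol, platinum isomerises double bonds little, and a tetrasubstituted C4a=C7a intermediate that left the surface would again be shielded on the same face by C7–Me, C6–OH and the already set C4–Me. The C6–O bond is homobenzylic and should not be hydrogenolysed. The product is deliberately "wrong" at C7 and C6 (both cis to the piperidine carbons); these are reset in steps 6, 7 and 10, so what the step contributes is the absolute configuration of C4, C4a and C7a.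

Step 6
Reactants: 9 (4R,4aS,6S,7R,7aR)-2,4,7-trimethyloctahydro-1H-cyclopenta[c]pyridin-6-ol
Product: 11 (4R,4aS,7S,7aR)-2,4,7-trimethyloctahydro-6H-cyclopenta[c]pyridin-6-one, via cis-ketone 10 (not isolated)
Conditions: TPAP (5 mol %), NMO (1.5 equiv), 4 Å MS, CH2Cl2, rt; filter; K2CO3 (0.3 equiv), MeOH, rt
Reagents that add atoms: none
Why: Ley–Griffith oxidation tolerates the tertiary amine and gives ketone 10; C7 is then the only enolisable stereocentre (C4a and C7a are β-carbons with no retro-Michael or retro-Mannich path), and base equilibration should move the methyl from the concave face, where it eclipses C7a–C1 under the piperidine ring, to the convex face, giving the 7S ketone.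

Step 7
Reactants: 11 (4R,4aS,7S,7aR)-2,4,7-trimethyloctahydro-6H-cyclopenta[c]pyridin-6-one
Product: 12 (4R,4aS,6S,7S,7aR)-2,4,7-trimethyloctahydro-1H-cyclopenta[c]pyridin-6-ol
Conditions: NaBH4, MeOH, −20 °C
Reagents that add atoms: none
Why: Hydride reduction of a cyclopentanone: a small hydride should attack the convex face of the cis-fused bicycle (the concave face is covered by C1 and C4 of the folded piperidine), which is also the trans-2-methylcyclopentanol preference of unhindered hydrides, so the concave-face (6S) alcohol trans to the C7 methyl is expected.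

Step 8
Reactants: 13 (E)-3-(4-hydroxyphenyl)prop-2-enoic acid (p-coumaric acid) (2 equiv; two molecules combine)
Product: 14 (1α,2α,3β,4β)-2,4-bis(4-hydroxyphenyl)cyclobutane-1,3-dicarboxylic acid
Conditions: finely ground crystals as a stirred suspension in hexane, hν (medium-pressure Hg lamp, Pyrex), rt
Reagents that add atoms: second molecule of 13, (E)-3-(4-hydroxyphenyl)prop-2-enoic acid, O=C(O)/C=C/c1ccc(O)cc1
Why: Topochemical [2+2] photodimerisation in the crystal: two molecules of 13 stacked as a centrosymmetric head-to-tail pair, with parallel C=C bonds within bonding distance, join through two new C–C bonds, which fixes the regiochemistry and all four ring centres of the α-truxillic pattern at once. The lattice suppresses E/Z isomerisation.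

Step 9
Reactants: 14 (1α,2α,3β,4β)-2,4-bis(4-hydroxyphenyl)cyclobutane-1,3-dicarboxylic acid
Product: 16 (1α,2α,3β,4β)-2,4-bis{4-[(tert-butyldimethylsilyl)oxy]phenyl}cyclobutane-1,3-dicarboxylic acid, via tetrasilyl derivative 15 (not isolated)
Conditions: TBSCl (4.4 equiv), imidazole (9 equiv), DMF, rt; then THF/AcOH/H2O, rt
Reagents that add atoms: tert-butyldimethylsilyl chloride (4 equiv consumed in forming 15; two silyl groups remain in 16), CC(C)(C)[Si](C)(C)Cl
Why: Exhaustive silylation followed by selective hydrolysis of the two silyl esters, which are far more labile to aqueous acid than aryl silyl ethers; only the weak base imidazole is present, so the cyclobutane α-centres are not at risk.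

Step 10
Reactants: 16 (1α,2α,3β,4β)-2,4-bis{4-[(tert-butyldimethylsilyl)oxy]phenyl}cyclobutane-1,3-dicarboxylic acid; 12 (4R,4aS,6S,7S,7aR)-2,4,7-trimethyloctahydro-1H-cyclopenta[c]pyridin-6-ol (2.4 equiv)
Product: 17 bis[(4R,4aS,6R,7S,7aR)-2,4,7-trimethyloctahydro-1H-cyclopenta[c]pyridin-6-yl] (1α,2α,3β,4β)-2,4-bis{4-[(tert-butyldimethylsilyl)oxy]phenyl}cyclobutane-1,3-dicarboxylate
Conditions: PPh3 (3 equiv), DIAD (3 equiv), THF, 0 °C to rt
Reagents that add atoms: none
Why: Twofold Mitsunobu esterification: each C6–OH is activated as the alkoxyphosphonium ion and displaced by carboxylate with inversion (6S to 6R), the nucleophile entering from the open convex face; the ring nitrogen lies on the same side as the leaving group and cannot participate, and no base reaches the cyclobutane α-CH.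

Step 11
Reactants: 17 bis[(4R,4aS,6R,7S,7aR)-2,4,7-trimethyloctahydro-1H-cyclopenta[c]pyridin-6-yl] (1α,2α,3β,4β)-2,4-bis{4-[(tert-butyldimethylsilyl)oxy]phenyl}cyclobutane-1,3-dicarboxylate
Product: 18 bis[(4R,4aS,6R,7S,7aR)-2,4,7-trimethyloctahydro-1H-cyclopenta[c]pyridin-6-yl] (1α,2α,3β,4β)-2,4-bis(4-hydroxyphenyl)cyclobutane-1,3-dicarboxylate (CNP0180864.2)
Conditions: TBAF (2.5 equiv), AcOH (3 equiv), THF, 0 °C
Reagents that add atoms: none
Why: Fluoride cleavage of aryl silyl ethers, buffered with acetic acid so that neither phenoxide nor fluoride attacks the hindered esters or epimerises the cyclobutane centres.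

**Compound list**

1 | 3-bromo-4,5-dimethylpyridine | Cc1cncc(Br)c1C | starting material
2 | acrolein (prop-2-enal) | C=CC=O | starting material
3 | (3-bromo-5-methylpyridin-4-yl)methyllithium | [Li]Cc1c(C)cncc1Br | intermediate
4 | rac-1-(3-bromo-5-methylpyridin-4-yl)but-3-en-2-ol | C=CC(O)Cc1c(C)cncc1Br | intermediate
5 | rac-4-methyl-7-methylidene-6,7-dihydro-5H-cyclopenta[c]pyridin-6-ol | C=C1C(O)Cc2c(C)cncc21 | intermediate
6 | rac-4,7-dimethyl-5,7-dihydro-6H-cyclopenta[c]pyridin-6-one | CC1C(=O)Cc2c(C)cncc21 | intermediate
7 | (6S,7R)-4,7-dimethyl-6,7-dihydro-5H-cyclopenta[c]pyridin-6-ol | C[C@H]1[C@@H](O)Cc2c(C)cncc21 | intermediate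
8 | (6S,7R)-6-hydroxy-2,4,7-trimethyl-6,7-dihydro-5H-cyclopenta[c]pyridin-2-ium 4-methylbenzenesulfonate | C[C@H]1[C@@H](O)Cc2c(C)c[n+](C)cc21.Cc1ccc(S(=O)(=O)[O-])cc1 | intermediate
9 | (4R,4aS,6S,7R,7aR)-2,4,7-trimethyloctahydro-1H-cyclopenta[c]pyridin-6-ol | C[C@@H]1[C@@H]2CN(C)C[C@H](C)[C@@H]2C[C@@H]1O | intermediate
10 | (4R,4aS,7R,7aR)-2,4,7-trimethyloctahydro-6H-cyclopenta[c]pyridin-6-one | C[C@@H]1[C@@H]2CN(C)C[C@H](C)[C@@H]2CC1=O | intermediate
11 | (4R,4aS,7S,7aR)-2,4,7-trimethyloctahydro-6H-cyclopenta[c]pyridin-6-one | C[C@H]1[C@@H]2CN(C)C[C@H](C)[C@@H]2CC1=O | intermediate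
12 | (4R,4aS,6S,7S,7aR)-2,4,7-trimethyloctahydro-1H-cyclopenta[c]pyridin-6-ol | C[C@H]1[C@@H]2CN(C)C[C@H](C)[C@@H]2C[C@@H]1O | intermediate
13 | (E)-3-(4-hydroxyphenyl)prop-2-enoic acid | O=C(O)/C=C/c1ccc(O)cc1 | starting material
14 | (1α,2α,3β,4β)-2,4-bis(4-hydroxyphenyl)cyclobutane-1,3-dicarboxylic acid | OC(=O)[C@H]1[C@H](c2ccc(O)cc2)[C@H](C(=O)O)[C@H]1c1ccc(O)cc1 | intermediate
15 | bis(tert-butyldimethylsilyl) (1α,2α,3β,4β)-2,4-bis{4-[(tert-butyldimethylsilyl)oxy]phenyl}cyclobutane-1,3-dicarboxylate | CC(C)(C)[Si](C)(C)OC(=O)[C@H]1[C@H](c2ccc(O[Si](C)(C)C(C)(C)C)cc2)[C@H](C(=O)O[Si](C)(C)C(C)(C)C)[C@H]1c1ccc(O[Si](C)(C)C(C)(C)C)cc1 | intermediate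
16 | (1α,2α,3β,4β)-2,4-bis{4-[(tert-butyldimethylsilyl)oxy]phenyl}cyclobutane-1,3-dicarboxylic acid | OC(=O)[C@H]1[C@H](c2ccc(O[Si](C)(C)C(C)(C)C)cc2)[C@H](C(=O)O)[C@H]1c1ccc(O[Si](C)(C)C(C)(C)C)cc1 | intermediate
17 | bis[(4R,4aS,6R,7S,7aR)-2,4,7-trimethyloctahydro-1H-cyclopenta[c]pyridin-6-yl] (1α,2α,3β,4β)-2,4-bis{4-[(tert-butyldimethylsilyl)oxy]phenyl}cyclobutane-1,3-dicarboxylate | C[C@H]1[C@@H]2CN(C)C[C@H](C)[C@@H]2C[C@H]1OC(=O)[C@H]1[C@H](c2ccc(O[Si](C)(C)C(C)(C)C)cc2)[C@H](C(=O)O[C@@H]2C[C@@H]3[C@@H](CN(C)C[C@@H]3C)[C@@H]2C)[C@H]1c1ccc(O[Si](C)(C)C(C)(C)C)cc1 | intermediate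
18 | bis[(4R,4aS,6R,7S,7aR)-2,4,7-trimethyloctahydro-1H-cyclopenta[c]pyridin-6-yl] (1α,2α,3β,4β)-2,4-bis(4-hydroxyphenyl)cyclobutane-1,3-dicarboxylate | C[C@H]1[C@@H]2CN(C)C[C@H](C)[C@@H]2C[C@H]1OC(=O)[C@H]1[C@H](c2ccc(O)cc2)[C@H](C(=O)O[C@@H]2C[C@@H]3[C@@H](CN(C)C[C@@H]3C)[C@@H]2C)[C@H]1c1ccc(O)cc1 | target

**Step count and risk**

Total: 11 steps. Longest linear sequence: 9 steps (steps 1–7, then 10 and 11); steps 8 and 9 form the short second branch.

Step 5 (key step). The most likely failure is incomplete facial discrimination by the small C6–OH/C7–Me pair, or erosion of the cis relationship at C4 when a half-reduced enamine leaves the surface and equilibrates through its iminium ion. Fallback, from 7 back to 9: the hydroxyl is first converted into a bulky shield and the ring is reduced as the N–H pyridinium ion in acid, with methylation afterwards. Thus 7 is silylated (TIPSOTf, 2,6-lutidine) to (6S,7R)-4,7-dimethyl-6-[(triisopropylsilyl)oxy]-6,7-dihydro-5H-cyclopenta[c]pyridine F1. F1 is hydrogenated as its hydrochloride over Rh/C in acetic acid to the secondary amine (4R,4aS,6S,7R,7aR)-4,7-dimethyl-6-[(triisopropylsilyl)oxy]octahydro-1H-cyclopenta[c]pyridine F2. Reductive methylation (aqueous formaldehyde, NaBH(OAc)3) gives the N-methyl silyl ether (4R,4aS,6S,7R,7aR)-2,4,7-trimethyl-6-[(triisopropylsilyl)oxy]octahydro-1H-cyclopenta[c]pyridine F3, and TBAF returns 9.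

Step 2. The carbopalladation itself is routine; the weak point is the isomerisation, where Pd–H may be scavenged by the base before it walks the double bond into the enol, and the enolisable 2-indanone-type product may self-condense under hot basic conditions. Fallback, from 1 to 6, by a Dieckmann route with no palladium hydride chemistry: α-arylation of tert-butyl propanoate with 1 (Pd/P(t-Bu)3, LiHMDS) gives rac-tert-butyl 2-(4,5-dimethylpyridin-3-yl)propanoate F4. Lateral lithiation with excess LDA and diethyl carbonate gives the diester rac-tert-butyl 2-[4-(2-ethoxy-2-oxoethyl)-5-methylpyridin-3-yl]propanoate F5. KOt-Bu closes the ring to the β-keto ester rac-tert-butyl 4,7-dimethyl-6-oxo-6,7-dihydro-5H-cyclopenta[c]pyridine-7-carboxylate F6, and trifluoroacetic acid with gentle warming removes the ester and decarboxylates to 6.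

Step 3. The ketone is flanked by two benzylic-type α-carbons, so enantioface discrimination by the catalyst may be weak, and racemisation at C7 may not keep pace with reduction, which would lower both the enantiomeric and the cis/trans purity. Fallback, from 6 to 7: reduction with L-Selectride (hydride anti to the methyl) gives the racemic cis alcohol rac-(6S*,7R*)-4,7-dimethyl-6,7-dihydro-5H-cyclopenta[c]pyridin-6-ol F7. Lipase-catalysed acylation (Candida antarctica lipase B, vinyl acetate) should, by the usual empirical preference for secondary alcohols, convert the unwanted enantiomer into (6R,7S)-4,7-dimethyl-6,7-dihydro-5H-cyclopenta[c]pyridin-6-yl acetate F8 and leave 7, which is separated by chromatography.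

Step 10. The activated C6 centre is secondary and flanked by the C7 methyl, so elimination to the cyclopentene or stalling at the mono-ester may outrun the second substitution. Fallback, from 12 to 17, separating inversion from acylation: Mitsunobu reaction of 12 with 4-nitrobenzoic acid gives the inverted ester (4R,4aS,6R,7S,7aR)-2,4,7-trimethyloctahydro-1H-cyclopenta[c]pyridin-6-yl 4-nitrobenzoate F10. Methanolysis (K2CO3, MeOH) gives the convex-face alcohol (4R,4aS,6R,7S,7aR)-2,4,7-trimethyloctahydro-1H-cyclopenta[c]pyridin-6-ol F9. F9 is then acylated twice by 16 under Yamaguchi conditions (2,4,6-trichlorobenzoyl chloride, Et3N, then DMAP) with retention, giving 17.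

Step 7. Facial selectivity of hydride delivery may be poor, because the convex face carries the C7 methyl while the concave face is covered by the piperidine ring. Fallback, from 11 to 17: the route is convergent at C6, so a mixture is separated and both epimers are used. The concave-face alcohol 12 goes through step 10 (inversion), and the convex-face alcohol (4R,4aS,6R,7S,7aR)-2,4,7-trimethyloctahydro-1H-cyclopenta[c]pyridin-6-ol F9 is esterified with 16 with retention (Yamaguchi conditions) to the same 17.

**Further compounds**

F1 | step 5 | (6S,7R)-4,7-dimethyl-6-[(triisopropylsilyl)oxy]-6,7-dihydro-5H-cyclopenta[c]pyridine | C[C@H]1[C@@H](O[Si](C(C)C)(C(C)C)C(C)C)Cc2c(C)cncc21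
F2 | step 5 | (4R,4aS,6S,7R,7aR)-4,7-dimethyl-6-[(triisopropylsilyl)oxy]octahydro-1H-cyclopenta[c]pyridine | C[C@@H]1[C@@H]2CNC[C@H](C)[C@@H]2C[C@@H]1O[Si](C(C)C)(C(C)C)C(C)C
F3 | step 5 | (4R,4aS,6S,7R,7aR)-2,4,7-trimethyl-6-[(triisopropylsilyl)oxy]octahydro-1H-cyclopenta[c]pyridine | C[C@@H]1[C@@H]2CN(C)C[C@H](C)[C@@H]2C[C@@H]1O[Si](C(C)C)(C(C)C)C(C)C
F4 | step 2 | rac-tert-butyl 2-(4,5-dimethylpyridin-3-yl)propanoate | CC(C(=O)OC(C)(C)C)c1cncc(C)c1C
F5 | step 2 | rac-tert-butyl 2-[4-(2-ethoxy-2-oxoethyl)-5-methylpyridin-3-yl]propanoate | CCOC(=O)Cc1c(C)cncc1C(C)C(=O)OC(C)(C)C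
F6 | step 2 | rac-tert-butyl 4,7-dimethyl-6-oxo-6,7-dihydro-5H-cyclopenta[c]pyridine-7-carboxylate | CC1(C(=O)OC(C)(C)C)C(=O)Cc2c(C)cncc21
F7 | step 3 | rac-(6S*,7R*)-4,7-dimethyl-6,7-dihydro-5H-cyclopenta[c]pyridin-6-ol (racemate, relative configuration as drawn) | C[C@H]1[C@@H](O)Cc2c(C)cncc21
F8 | step 3 | (6R,7S)-4,7-dimethyl-6,7-dihydro-5H-cyclopenta[c]pyridin-6-yl acetate | C[C@@H]1[C@H](OC(C)=O)Cc2c(C)cncc21
F9 | step 7 | (4R,4aS,6R,7S,7aR)-2,4,7-trimethyloctahydro-1H-cyclopenta[c]pyridin-6-ol | C[C@H]1[C@@H]2CN(C)C[C@H](C)[C@@H]2C[C@H]1O
F10 | step 10 | (4R,4aS,6R,7S,7aR)-2,4,7-trimethyloctahydro-1H-cyclopenta[c]pyridin-6-yl 4-nitrobenzoate | C[C@H]1[C@@H]2CN(C)C[C@H](C)[C@@H]2C[C@H]1OC(=O)c1ccc([N+](=O)[O-])cc1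
A1 | alternative 1 | (S)-4-[(tert-butyldimethylsilyl)oxy]cyclopent-2-en-1-one | O=C1C=C[C@@H](O[Si](C)(C)C(C)(C)C)C1
A2 | alternative 1 | (2R,3S,4S)-4-[(tert-butyldimethylsilyl)oxy]-3-methyl-2-{[methyl(2-methylprop-2-en-1-yl)amino]methyl}cyclopentan-1-one | C[C@H]1[C@H](CN(C)CC(C)=C)C(=O)C[C@@H]1O[Si](C)(C)C(C)(C)C
A3 | alternative 2 | (R)-N-(but-2-yn-1-yl)-4-methyl-N-(2-methylbut-3-en-1-yl)benzenesulfonamide | CC#CCN(C[C@H](C)C=C)S(=O)(=O)c1ccc(C)cc1
A4 | alternative 2 | (4R,4aS)-4,7-dimethyl-2-(4-methylbenzenesulfonyl)-1,2,3,4,4a,5-hexahydro-6H-cyclopenta[c]pyridin-6-one | CC1=C2CN(S(=O)(=O)c3ccc(C)cc3)C[C@H](C)[C@@H]2CC1=O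
A5 | alternative 3 | (4R,4aS,6R,7S,7aR)-2,4,7-trimethyloctahydro-1H-cyclopenta[c]pyridin-6-yl (E)-3-(4-hydroxyphenyl)prop-2-enoate | C[C@H]1[C@@H]2CN(C)C[C@H](C)[C@@H]2C[C@H]1OC(=O)/C=C/c1ccc(O)cc1
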